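Ring labels: rings A and C are the benzopyranone (isoflavone numbering), ring B is the pendant aryl (primed atoms), and ring D is the dimethylpyran fused at C2'–C3'.
Enabling feature: the neighbouring ring A carbons C8a and C4a carry the ring C oxygen O1 and the ring C carbonyl carbon C4. A carboxylate that inserts into an aryne leaves exactly this vicinal O/C(=O) pair, and C2 is the enol ether carbon next to it.
Retrosynthesis: both MOM ethers come off and a temporary chlorine is placed at C5. Then C8a–O1, C4a–C4 and O1–C2 are cut together, giving a chloroaryne and a 3-methoxy-2-arylacrylic acid. The acid is cut at Cα=CH(OMe), at C1'–Cα and at ring D.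
Forward order: rings B and A are bought as simple benzenes. Ring D closes first (step 4), the C3/C4 and C2 carbons follow (steps 5 and 6), ring A is armed as an aryne precursor (steps 8–11), and ring C closes last (step 12).
Stereochemistry: the target has no stereocentre. The only stereo element on the way, the alkene of the acrylic acid, disappears on ring closure.

Key step: step 12

Remark: the β-methoxyacrylate unit is drawn throughout as the E isomer, the one expected to dominate. The Z isomer would behave the same way in the key step.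

Step 1
Reactants: 1 5-bromo-2-hydroxy-3-methoxybenzaldehyde
Product: 2 5-bromo-3-methoxy-2-(methoxymethoxy)benzaldehyde
Conditions: MOMCl, i-Pr2NEt, CH2Cl2, 0 °C to rt
Reagents that add atoms: chloromethyl methyl ether (MOMCl), COCCl
Why: Base-mediated O-alkylation (MOM acetal formation) of the only phenol should be clean, and masking this oxygen, the future C4' hydroxyl, before its neighbour exists means two catechol hydroxyls never have to be told apart.

Step 2
Reactants: 2 5-bromo-3-methoxy-2-(methoxymethoxy)benzaldehyde
Product: 4 5-bromo-3-methoxy-2-(methoxymethoxy)phenol, via aryl formate 3 (not isolated)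
Conditions: mCPBA, CH2Cl2, 0 °C to rt; then K2CO3 (cat.), MeOH, rt
Reagents that add atoms: 3-chloroperbenzoic acid (mCPBA), O=C(OO)c1cccc(Cl)c1
Why: Baeyer–Villiger oxidation of a benzaldehyde with an ortho alkoxy donor proceeds by aryl migration to the formate, which catalytic carbonate in methanol transesterifies to the phenol, and no alkene is yet present to compete for the peracid.

Step 3
Reactants: 4 5-bromo-3-methoxy-2-(methoxymethoxy)phenol; 5 3-chloro-3-methylbut-1-yne
Product: 6 5-bromo-1-methoxy-2-(methoxymethoxy)-3-[(2-methylbut-3-yn-2-yl)oxy]benzene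
Conditions: DBU, CuCl2·2H2O (1 mol %), MeCN, 0 °C
Reagents that add atoms: none
Why: Copper-catalysed propargylic substitution of a tertiary propargyl chloride by a phenol under amidine base is the standard entry to aryl 1,1-dimethylpropargyl ethers and avoids the elimination seen under forcing Williamson conditions.

Step 4
Reactants: 6 5-bromo-1-methoxy-2-(methoxymethoxy)-3-[(2-methylbut-3-yn-2-yl)oxy]benzene
Product: 7 5-bromo-7-methoxy-8-(methoxymethoxy)-2,2-dimethyl-2H-chromene
Conditions: PhNEt2, 180 °C
Reagents that add atoms: none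
Why: An aromatic propargyl Claisen rearrangement followed by 1,5-hydrogen shift and oxa-6π electrocyclisation builds ring D, and because one ortho position carries the MOM ether the new C–C bond can form only at the carbon next to bromine, which is the C2'–C3' fusion the target needs.

Step 5
Reactants: 7 5-bromo-7-methoxy-8-(methoxymethoxy)-2,2-dimethyl-2H-chromene
Product: 8 methyl 2-[7-methoxy-8-(methoxymethoxy)-2,2-dimethyl-2H-chromen-5-yl]acetate
Conditions: BrZnCH2CO2Me (from BrCH2CO2Me, Zn dust, TMSCl cat., THF, 40 °C), Pd2(dba)3 (2.5 mol %), XPhos (10 mol %), THF, 65 °C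
Reagents that add atoms: bromo(2-methoxy-2-oxoethyl)zinc, COC(=O)C[Zn]Br
Why: Negishi-type cross-coupling of a Reformatsky reagent with an aryl bromide under a bulky biarylphosphine palladium catalyst is a much used route to arylacetates, and the nearly neutral zinc enolate should leave the acetal, the ring D alkene and the aryl ethers untouched.

Step 6
Reactants: 8 methyl 2-[7-methoxy-8-(methoxymethoxy)-2,2-dimethyl-2H-chromen-5-yl]acetate
Product: 10 methyl (E)-3-methoxy-2-[7-methoxy-8-(methoxymethoxy)-2,2-dimethyl-2H-chromen-5-yl]acrylate, via sodium enolate 9 (not isolated)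
Conditions: NaH, HCO2Me, THF–DMF, 0 °C to rt; then Me2SO4, rt
Reagents that add atoms: methyl formate, COC=O; dimethyl sulfate, COS(=O)(=O)OC
Why: Crossed Claisen condensation with methyl formate gives the stabilised formyl enolate, and its O-methylation by the hard electrophile dimethyl sulfate is the standard preparation of methyl 2-aryl-3-methoxyacrylates and should favour the E isomer.

Step 7
Reactants: 10 methyl (E)-3-methoxy-2-[7-methoxy-8-(methoxymethoxy)-2,2-dimethyl-2H-chromen-5-yl]acrylate
Product: 11 (E)-3-methoxy-2-[7-methoxy-8-(methoxymethoxy)-2,2-dimethyl-2H-chromen-5-yl]acrylic acid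
Conditions: LiOH·H2O, THF–MeOH–H2O, 40 °C; then 1 M HCl to pH 4, 0 °C
Reagents that add atoms: lithium hydroxide, [Li+].[OH-]
Why: Saponification by acyl–oxygen cleavage of 2-aryl-3-methoxyacrylic esters is known to stop at the stable acrylic acid, and cold acidification only to pH 4 should spare the MOM acetal and the enol ether.

Step 8
Reactants: 12 hydroquinone
Product: 13 4-(methoxymethoxy)phenol
Conditions: 12 (3 equiv), NaH (1 equiv), MOMCl (1 equiv), DMF, 0 °C
Reagents that add atoms: chloromethyl methyl ether (MOMCl), COCCl
Why: Statistical mono-O-alkylation of a symmetrical diphenol is biased towards the monoether by an excess of the cheap diphenol and one equivalent of base, and the surplus is removed by aqueous extraction.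

Step 9
Reactants: 13 4-(methoxymethoxy)phenol
Product: 14 2-chloro-4-(methoxymethoxy)phenol
Conditions: NCS (1.0 equiv), MeCN, 0 °C to rt, dark
Reagents that add atoms: N-chlorosuccinimide, O=C1CCC(=O)N1Cl
Why: Electrophilic aromatic chlorination follows the free hydroxyl, the strongest donor, to its ortho position because the para position is blocked, and NCS releases no mineral acid that could cleave the acetal.

Step 10
Reactants: 14 2-chloro-4-(methoxymethoxy)phenol
Product: 15 2-bromo-6-chloro-4-(methoxymethoxy)phenol
Conditions: NBS (1.0 equiv), CH2Cl2, 0 °C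
Reagents that add atoms: N-bromosuccinimide, O=C1CCC(=O)N1Br
Why: Electrophilic aromatic bromination is again governed by the hydroxyl group and takes its one remaining ortho position, as is usual for 2-halo-4-alkoxyphenols.

Step 11
Reactants: 15 2-bromo-6-chloro-4-(methoxymethoxy)phenol
Product: 18 2-chloro-4-(methoxymethoxy)-6-(trimethylsilyl)phenyl trifluoromethanesulfonate, via silyl ether 16 (not isolated), via lithium phenoxide 17 (not isolated)
Conditions: HMDS, THF, 70 °C, then evaporation; n-BuLi (1.05 equiv), THF, −78 °C; Tf2O, −78 to 0 °C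
Reagents that add atoms: hexamethyldisilazane, C[Si](C)(C)N[Si](C)(C)C; triflic anhydride, O=S(=O)(OS(=O)(=O)C(F)(F)F)C(F)(F)F
Why: O-silylation, bromine–lithium exchange, 1,3 O-to-C silyl migration (retro-Brook rearrangement) and triflation of the released phenoxide form the standard one-flask route from 2-bromophenols to 2-silylaryl triflates, and exchange at bromine at −78 °C should outrun attack on chlorine or ring deprotonation.

Step 12
Reactants: 11 (E)-3-methoxy-2-[7-methoxy-8-(methoxymethoxy)-2,2-dimethyl-2H-chromen-5-yl]acrylic acid; 18 2-chloro-4-(methoxymethoxy)-6-(trimethylsilyl)phenyl trifluoromethanesulfonate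
Product: 21 5-chloro-7-(methoxymethoxy)-3-[7-methoxy-8-(methoxymethoxy)-2,2-dimethyl-2H-chromen-5-yl]-4H-chromen-4-one, via aryne 19 (not isolated), via cesium acylphenoxide 20 (not isolated)
Conditions: 18 (1.5 equiv), CsF (4 equiv), THF, 125 °C, sealed tube
Reagents that add atoms: none
Why: Proposed new method: fluoride removes the silyl group of 18 and triflate leaves, giving aryne 19, to which the cesium carboxylate of 11 adds through oxygen at the aryne carbon remote from chlorine (bond C8a–O1), so that the negative charge develops on the carbon flanked by chlorine. That carbanion sits beside its own aryl ester and should attack the ester carbonyl 4-exo-trig (bond C4a–C4); fragmentation of the four-membered adduct at its C–O bond moves the acyl group from oxygen to carbon and frees phenoxide 20. Ring C then closes 6-endo-trig: the phenoxide oxygen adds to the methoxy-bearing alkene carbon of the vinylogous ester and methoxide is expelled (bond O1–C2), an addition–elimination in which the alkene geometry is lost and no stereocentre is formed. The closest known reaction type is the CsF-promoted insertion of arynes into the C–O bond of carboxylic acids, which gives 2-hydroxyaryl ketones and continues in the same flask to 4-chromanones from acrylic acids and to flavones from arylpropiolic acids, whereas 3-alkoxyacrylic acids have not been tried. The selectivity required is regiochemical, oxygen at C8a and acyl at C4a, and it is secured by the C5 chlorine, whose inductive pull distorts the aryne so that the distal carbon is the more electrophilic one and the anion is stabilised next to the halogen; the more distant C7 oxygen pulls the other way but only weakly. Hot THF is used because it offers no acidic C–H and because heat is known to favour acyl transfer over simple protonation to the aryl ester.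

Step 13
Reactants: 21 5-chloro-7-(methoxymethoxy)-3-[7-methoxy-8-(methoxymethoxy)-2,2-dimethyl-2H-chromen-5-yl]-4H-chromen-4-one
Product: 22 7-(methoxymethoxy)-3-[7-methoxy-8-(methoxymethoxy)-2,2-dimethyl-2H-chromen-5-yl]-4H-chromen-4-one
Conditions: Pd(OAc)2 (5 mol %), 2-(di-tert-butylphosphino)biphenyl (10 mol %), HCO2Na (3 equiv), MeOH–THF, 60 °C
Reagents that add atoms: none
Why: In this palladium-catalysed transfer hydrodehalogenation, zerovalent palladium with an electron-rich bulky phosphine inserts into the C5–Cl bond activated by the peri carbonyl, formate replaces chloride and loses CO2, and reductive elimination delivers C5–H without a metal surface that would hydrogenate ring D.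

Step 14
Reactants: 22 7-(methoxymethoxy)-3-[7-methoxy-8-(methoxymethoxy)-2,2-dimethyl-2H-chromen-5-yl]-4H-chromen-4-one
Product: 23 7-hydroxy-3-(8-hydroxy-7-methoxy-2,2-dimethyl-2H-chromen-5-yl)-4H-chromen-4-one
Conditions: HCl (0.5 M in MeOH), MeOH–THF, 40 °C
Reagents that add atoms: none
Why: Acid-catalysed transacetalisation of both aryl MOM ethers to dimethoxymethane in methanol is routine on isoflavones that carry a 2,2-dimethylchromene, provided acid strength and temperature are kept low.

Compound list
1 | 5-bromo-2-hydroxy-3-methoxybenzaldehyde | COc1cc(Br)cc(C=O)c1O | starting material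
2 | 5-bromo-3-methoxy-2-(methoxymethoxy)benzaldehyde | COCOc1c(OC)cc(Br)cc1C=O | intermediate
3 | 5-bromo-3-methoxy-2-(methoxymethoxy)phenyl formate | COCOc1c(OC)cc(Br)cc1OC=O | intermediate
4 | 5-bromo-3-methoxy-2-(methoxymethoxy)phenol | COCOc1c(OC)cc(Br)cc1O | intermediate
5 | 3-chloro-3-methylbut-1-yne | C#CC(C)(C)Cl | starting material
6 | 5-bromo-1-methoxy-2-(methoxymethoxy)-3-[(2-methylbut-3-yn-2-yl)oxy]benzene | COCOc1c(OC)cc(Br)cc1OC(C)(C)C#C | intermediate
7 | 5-bromo-7-methoxy-8-(methoxymethoxy)-2,2-dimethyl-2H-chromene | COCOc1c(OC)cc(Br)c2c1OC(C)(C)C=C2 | intermediate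
8 | methyl 2-[7-methoxy-8-(methoxymethoxy)-2,2-dimethyl-2H-chromen-5-yl]acetate | COC(=O)Cc1cc(OC)c(OCOC)c2c1C=CC(C)(C)O2 | intermediate
9 | sodium enolate of methyl 2-[7-methoxy-8-(methoxymethoxy)-2,2-dimethyl-2H-chromen-5-yl]-3-oxopropanoate (configurationally labile) | COC(=O)C(=C[O-])c1cc(OC)c(OCOC)c2c1C=CC(C)(C)O2.[Na+] | intermediate
10 | methyl (E)-3-methoxy-2-[7-methoxy-8-(methoxymethoxy)-2,2-dimethyl-2H-chromen-5-yl]acrylate | CO/C=C(/C(=O)OC)c1cc(OC)c(OCOC)c2c1C=CC(C)(C)O2 | intermediate
11 | (E)-3-methoxy-2-[7-methoxy-8-(methoxymethoxy)-2,2-dimethyl-2H-chromen-5-yl]acrylic acid | CO/C=C(/C(=O)O)c1cc(OC)c(OCOC)c2c1C=CC(C)(C)O2 | intermediate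
12 | hydroquinone | Oc1ccc(O)cc1 | starting material
13 | 4-(methoxymethoxy)phenol | COCOc1ccc(O)cc1 | intermediate
14 | 2-chloro-4-(methoxymethoxy)phenol | COCOc1ccc(O)c(Cl)c1 | intermediate
15 | 2-bromo-6-chloro-4-(methoxymethoxy)phenol | COCOc1cc(Cl)c(O)c(Br)c1 | intermediate
16 | [2-bromo-6-chloro-4-(methoxymethoxy)phenoxy]trimethylsilane | COCOc1cc(Cl)c(O[Si](C)(C)C)c(Br)c1 | intermediate
17 | lithium 2-chloro-4-(methoxymethoxy)-6-(trimethylsilyl)phenoxide | COCOc1cc(Cl)c([O-])c([Si](C)(C)C)c1.[Li+] | intermediate
18 | 2-chloro-4-(methoxymethoxy)-6-(trimethylsilyl)phenyl trifluoromethanesulfonate | COCOc1cc(Cl)c(OS(=O)(=O)C(F)(F)F)c([Si](C)(C)C)c1 | intermediate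
19 | 3-chloro-5-(methoxymethoxy)benzyne | COCOC1=CC#CC(Cl)=C1 | intermediate
20 | cesium 3-chloro-2-{(E)-3-methoxy-2-[7-methoxy-8-(methoxymethoxy)-2,2-dimethyl-2H-chromen-5-yl]acryloyl}-5-(methoxymethoxy)phenoxide | CO/C=C(/C(=O)c1c(Cl)cc(OCOC)cc1[O-])c1cc(OC)c(OCOC)c2c1C=CC(C)(C)O2.[Cs+] | intermediate
21 | 5-chloro-7-(methoxymethoxy)-3-[7-methoxy-8-(methoxymethoxy)-2,2-dimethyl-2H-chromen-5-yl]-4H-chromen-4-one | COCOc1cc(Cl)c2c(c1)occ(-c1cc(OC)c(OCOC)c3c1C=CC(C)(C)O3)c2=O | intermediate
22 | 7-(methoxymethoxy)-3-[7-methoxy-8-(methoxymethoxy)-2,2-dimethyl-2H-chromen-5-yl]-4H-chromen-4-one | COCOc1ccc2c(c1)occ(-c1cc(OC)c(OCOC)c3c1C=CC(C)(C)O3)c2=O | intermediate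
23 | 7-hydroxy-3-(8-hydroxy-7-methoxy-2,2-dimethyl-2H-chromen-5-yl)-4H-chromen-4-one | COc1cc(-c2coc3cc(O)ccc3c2=O)c2c(c1O)OC(C)(C)C=C2 | target

Total step count: 14. Longest linear sequence: 10 (steps 1–7, then 12–14). The aryne precursor is a four-step side branch (steps 8–11).

Steps most likely to fail

Step 12.
- **Risk:** the aryl anion may be protonated, or may shed chloride, before the acyl group has moved. The carboxylate may add at the wrong aryne carbon. The hindered α-aryl acrylate carbonyl may resist the four-membered transition state.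
- **Fallback:** give up the aryne and join C3 to C1' by Suzuki–Miyaura coupling. The fallback sets out from bromide 7. Miyaura borylation (B2pin2, PdCl2(dppf), KOAc, dioxane, 90 °C) should give 2-[7-methoxy-8-(methoxymethoxy)-2,2-dimethyl-2H-chromen-5-yl]-4,4,5,5-tetramethyl-1,3,2-dioxaborolane F1.
- **Coupling partner:** it comes from purchased 2,4-dihydroxyacetophenone. MOMCl and K2CO3 in acetone protect the non-chelated hydroxyl to give 1-[2-hydroxy-4-(methoxymethoxy)phenyl]ethanone F2. Heating with DMF dimethyl acetal gives (E)-3-(dimethylamino)-1-[2-hydroxy-4-(methoxymethoxy)phenyl]prop-2-en-1-one F3. Iodine in CHCl3 closes and iodinates it to 3-iodo-7-(methoxymethoxy)-4H-chromen-4-one F4.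
- **Return to the route:** coupling of F1 with F4 (Pd(PPh3)4, K2CO3, dioxane–H2O, 80 °C) comes back at 22.

Step 13.
- **Risk:** the palladium hydride may add to the ring D alkene or to the C2=C3 bond of ring C, so that over-reduction accompanies loss of chlorine.
- **Fallback:** avoid any metal hydride. The fallback sets out from 21. Miyaura borylation of the C5–Cl bond (B2pin2, Pd2(dba)3, XPhos, KOAc, dioxane, 100 °C) should give 7-(methoxymethoxy)-3-[7-methoxy-8-(methoxymethoxy)-2,2-dimethyl-2H-chromen-5-yl]-5-(4,4,5,5-tetramethyl-1,3,2-dioxaborolan-2-yl)-4H-chromen-4-one F5.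
- **Return to the route:** protodeboronation, which is easy for a boronate ortho to a carbonyl (AgNO3 cat., Et3N, EtOH–H2O, 80 °C), comes back at 22.

Step 14.
- **Risk:** Brønsted acid may protonate the electron-rich ring D double bond, so that methanol addition or dimerisation sets in before both acetals have gone.
- **Fallback:** replace acid solvolysis by a protecting-group exchange. The fallback sets out from 22. TMSOTf and 2,2'-bipyridyl in MeCN (0 °C to rt) should convert both aryl MOM ethers, without free acid, into 3-{7-methoxy-2,2-dimethyl-8-[(trimethylsilyl)oxy]-2H-chromen-5-yl}-7-[(trimethylsilyl)oxy]-4H-chromen-4-one F6.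
- **Return to the route:** water hydrolyses F6 at neutral pH, which comes back at 23.

Further compounds
F1 | step 12 | 2-[7-methoxy-8-(methoxymethoxy)-2,2-dimethyl-2H-chromen-5-yl]-4,4,5,5-tetramethyl-1,3,2-dioxaborolane | COCOc1c(OC)cc(B3OC(C)(C)C(C)(C)O3)c2c1OC(C)(C)C=C2
F2 | step 12 | 1-[2-hydroxy-4-(methoxymethoxy)phenyl]ethanone | CC(=O)c1ccc(OCOC)cc1O
F3 | step 12 | (E)-3-(dimethylamino)-1-[2-hydroxy-4-(methoxymethoxy)phenyl]prop-2-en-1-one | CN(C)/C=C/C(=O)c1ccc(OCOC)cc1O
F4 | step 12 | 3-iodo-7-(methoxymethoxy)-4H-chromen-4-one | COCOc1ccc2c(c1)occ(I)c2=O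
F5 | step 13 | 7-(methoxymethoxy)-3-[7-methoxy-8-(methoxymethoxy)-2,2-dimethyl-2H-chromen-5-yl]-5-(4,4,5,5-tetramethyl-1,3,2-dioxaborolan-2-yl)-4H-chromen-4-one | COCOc1cc(B4OC(C)(C)C(C)(C)O4)c2c(c1)occ(-c1cc(OC)c(OCOC)c3c1C=CC(C)(C)O3)c2=O
F6 | step 14 | 3-{7-methoxy-2,2-dimethyl-8-[(trimethylsilyl)oxy]-2H-chromen-5-yl}-7-[(trimethylsilyl)oxy]-4H-chromen-4-one | COc1cc(-c2coc3cc(O[Si](C)(C)C)ccc3c2=O)c2c(c1O[Si](C)(C)C)OC(C)(C)C=C2
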